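**Plan**
1. Retrosynthesis first removes the protecting groups and takes the C4 ketone back to a CH2 (benzylic oxidation). Ring C, a chroman, is then cut at O1–C2 and C3–C4: C2 is benzylic to the electron-rich 4-hydroxy-2-methoxyphenyl ring B, and O1 and C4 sit ortho to each other on ring A, so ring C is the [4+2] adduct of a ring A ortho-quinone methide and a ring B styrene.
2. Next the aryl–alkyl bond C8–C1'' is cut (Negishi coupling), then the C2''–prenyl bond (auxiliary-controlled enolate alkylation) and the C1''–C2'' bond (carboxylation of a Grignard reagent).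
3. Forward: side-chain iodide (6 steps), coupling to the ring A iodide, reduction to the ortho-hydroxybenzyl alcohol, closure of ring C by cycloaddition (the only ring formed), C4 oxidation, global deprotection.
4. Stereochemistry: C3'' comes from (S)-3-bromo-2-methylpropan-1-ol, C2'' from an (S)-4-benzyloxazolidinone alkylation, and C2 from a chiral phosphoric acid in the cycloaddition.

Key step: step 13

Remarks and assumptions
- TBS = tert-butyldimethylsilyl, MOM = methoxymethyl. Side-chain locants: C1'' (ArCH2), C2'' (prenyl-bearing CH), C3'' (methyl-bearing CH), C4'' (CH2O). "SC" in names means the (2R,3R)-4-(TBS-oxy)-3-methyl-2-(3-methylbut-2-en-1-yl)butyl group.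
- Assumption: iodination of the bis-MOM aldehyde occurs ortho to the chelated free phenol, as is usual for 2-hydroxy-4,6-dialkoxyaryl carbonyl compounds.
- Assumption: the enantiomer of the phosphoric acid is chosen so that the (2S) product is formed.

**Step 1**
Reactants: 1 (S)-3-bromo-2-methylpropan-1-ol
Product: 2 (S)-(3-bromo-2-methylpropoxy)(tert-butyl)dimethylsilane
Conditions: TBSCl, imidazole, CH2Cl2, 0 °C → rt
Reagents that add atoms: tert-butyldimethylsilyl chloride, CC(C)(C)[Si](C)(C)Cl
Why: Imidazole-promoted silylation of the primary alcohol leaves the stereocentre (future C3'') untouched and installs an ether that should survive the organometallic, hydride and oxidation steps until the final acid treatment.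

**Step 2**
Reactants: 2 (S)-(3-bromo-2-methylpropoxy)(tert-butyl)dimethylsilane
Product: 4 (R)-4-(TBS-oxy)-3-methylbutanoic acid, via Grignard reagent 3 (not isolated)
Conditions: Mg, I2 (cat.), THF, reflux; then CO2, −20 °C → rt; aq. citric acid to pH 4
Reagents that add atoms: carbon dioxide, O=C=O
Why: Grignard formation from the primary bromide and carboxylation adds the carbon that becomes C1'' and makes the former CH2Br carbon the enolisable position (future C2''), the β-stereocentre not being involved.

**Step 3**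
Reactants: 4 (R)-4-(TBS-oxy)-3-methylbutanoic acid; 5 (S)-4-benzyloxazolidin-2-one
Product: 7 (S)-4-benzyl-3-[(R)-4-(TBS-oxy)-3-methylbutanoyl]oxazolidin-2-one, via mixed pivalic anhydride 6 (not isolated)
Conditions: PivCl, Et3N, THF, −20 °C; then LiCl, 5, −20 °C → rt
Reagents that add atoms: none
Why: N-Acylation of the oxazolidinone through the pivaloyl mixed anhydride is the standard mild way to attach the auxiliary and is selective for the less hindered carbonyl of the anhydride.

**Step 4**
Reactants: 7 (S)-4-benzyl-3-[(R)-4-(TBS-oxy)-3-methylbutanoyl]oxazolidin-2-one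
Product: 9 (S)-4-benzyl-3-[(2S,3R)-4-(TBS-oxy)-3-methyl-2-(3-methylbut-2-en-1-yl)butanoyl]oxazolidin-2-one, via sodium enolate 8 (not isolated)
Conditions: NaN(SiMe3)2, THF, −78 °C; prenyl bromide, −78 → −40 °C
Reagents that add atoms: 1-bromo-3-methylbut-2-ene (prenyl bromide), CC(C)=CCBr
Why: In this Evans alkylation the chelated (Z)-enolate is shielded on one face by the benzyl group, so prenyl bromide should enter from the other face and set C2'' under auxiliary control, the existing β-stereocentre being a spectator.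

**Step 5**
Reactants: 9 (S)-4-benzyl-3-[(2S,3R)-4-(TBS-oxy)-3-methyl-2-(3-methylbut-2-en-1-yl)butanoyl]oxazolidin-2-one
Product: 10 (2S,3R)-4-(TBS-oxy)-3-methyl-2-(3-methylbut-2-en-1-yl)butan-1-ol
Conditions: LiBH4, H2O (1 equiv), Et2O, 0 °C
Reagents that add atoms: none
Why: Reductive cleavage of the N-acyloxazolidinone by borohydride at the exocyclic carbonyl gives the primary alcohol without enolisation, so C2'' is not at risk, and leaves the silyl ether and alkene intact.

**Step 6**
Reactants: 10 (2S,3R)-4-(TBS-oxy)-3-methyl-2-(3-methylbut-2-en-1-yl)butan-1-ol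
Product: 11 tert-butyl{[(2R,3S)-3-(iodomethyl)-2,6-dimethylhept-5-en-1-yl]oxy}dimethylsilane
Conditions: I2, PPh3, imidazole, CH2Cl2, 0 °C → rt, dark
Reagents that add atoms: iodine, II
Why: Appel-type iodination proceeds by SN2 displacement at the primary carbon only, so neither stereocentre is touched.

**Step 7**
Reactants: 12 2,4,6-trihydroxybenzaldehyde
Product: 13 2-hydroxy-4,6-bis(methoxymethoxy)benzaldehyde
Conditions: MOMCl (2.1 equiv), i-Pr2NEt, CH2Cl2, 0 °C → rt
Reagents that add atoms: chloromethyl methyl ether, COCCl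
Why: O-Alkylation with the chloromethyl ether should stop at the bis-ether because the phenol hydrogen-bonded to the aldehyde is the least nucleophilic, which singles out the oxygen that becomes O1.

**Step 8**
Reactants: 13 2-hydroxy-4,6-bis(methoxymethoxy)benzaldehyde
Product: 14 2-hydroxy-3-iodo-4,6-bis(methoxymethoxy)benzaldehyde
Conditions: BnMe3N+ ICl2−, CaCO3, CH2Cl2–MeOH, rt
Reagents that add atoms: benzyltrimethylammonium dichloroiodate, C[N+](C)(C)Cc1ccccc1.Cl[I-]Cl
Why: Buffered electrophilic aromatic iodination is expected ortho to the free chelated phenol, placing the halogen on the carbon that becomes C8 while the MOM ethers are protected from acid by the carbonate.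

**Step 9**
Reactants: 14 2-hydroxy-3-iodo-4,6-bis(methoxymethoxy)benzaldehyde
Product: 15 2-formyl-6-iodo-3,5-bis(methoxymethoxy)phenyl acetate
Conditions: Ac2O, pyridine, DMAP (cat.), CH2Cl2, 0 °C → rt
Reagents that add atoms: acetic anhydride, CC(=O)OC(C)=O
Why: Acetylation masks the acidic phenol so that it cannot protonate the alkylzinc reagent, and the acetate is later removed by the same hydride that reduces the aldehyde.

**Step 10**
Reactants: 11 tert-butyl{[(2R,3S)-3-(iodomethyl)-2,6-dimethylhept-5-en-1-yl]oxy}dimethylsilane; 15 2-formyl-6-iodo-3,5-bis(methoxymethoxy)phenyl acetate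
Product: 17 2-SC-6-formyl-3,5-bis(methoxymethoxy)phenyl acetate, via alkylzinc iodide 16 (not isolated)
Conditions: Zn dust (activated with BrCH2CH2Br and Me3SiCl), LiCl, THF, 40 °C; then 15, Pd(OAc)2 (4 mol%), SPhos (8 mol%), THF, 25 → 45 °C
Reagents that add atoms: none
Why: In this Negishi sp3–sp2 coupling the aryl iodide adds oxidatively to zerovalent palladium, the primary alkylzinc transmetalates, and the bulky biarylphosphine favours reductive elimination over β-hydride loss at the di-ortho-substituted centre, the alkylzinc halide tolerating aldehyde, acetate, acetal and silyl ether groups.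

**Step 11**
Reactants: 17 2-SC-6-formyl-3,5-bis(methoxymethoxy)phenyl acetate
Product: 18 2-SC-6-(hydroxymethyl)-3,5-bis(methoxymethoxy)phenol
Conditions: LiAlH4, THF, 0 °C; aq. KNaC4H4O6 work-up; product kept free of acid
Reagents that add atoms: none
Why: Hydride reduction converts the aldehyde to the benzylic alcohol and cleaves the aryl acetate in one operation, giving the ortho-hydroxybenzyl alcohol in which only the phenol flanked by CH2OH and the side chain is free.

**Step 12**
Reactants: 19 4-hydroxy-2-methoxybenzaldehyde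
Product: 20 4-ethenyl-3-methoxyphenol
Conditions: Ph3PCH3Br, KOt-Bu (2.5 equiv each), THF, 0 °C → rt; used freshly
Reagents that add atoms: methyltriphenylphosphonium bromide, C[P+](c1ccccc1)(c1ccccc1)c1ccccc1.[Br-]
Why: Wittig methylenation with excess ylide tolerates the phenoxide and gives the vinylphenol directly, which is used at once because such styrenes polymerise on storage.

**Step 13**
Reactants: 18 2-SC-6-(hydroxymethyl)-3,5-bis(methoxymethoxy)phenol; 20 4-ethenyl-3-methoxyphenol
Product: 22 4-[(2S)-8-SC-5,7-bis(methoxymethoxy)-3,4-dihydro-2H-chromen-2-yl]-3-methoxyphenol, via ortho-quinone methide 21 (not isolated)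
Conditions: TRIP [3,3'-bis(2,4,6-triisopropylphenyl)-1,1'-binaphthyl-2,2'-diyl hydrogen phosphate] (10 mol%, the enantiomer that delivers the (2S)-chroman), 20 (3 equiv), 4 Å MS, PhMe, 0 °C → rt, 18 added slowly; Et3N quench
Reagents that add atoms: none
Why: The chiral phosphoric acid ionises the benzylic alcohol of 18 to the ortho-quinone methide 21 and holds it by a hydrogen bond to its carbonyl oxygen while the phosphoryl oxygen binds the 4-hydroxyl of 20; the terminal CH2 of the styrene then attacks the methide carbon (future C4) and the ring A oxygen closes on the benzylic carbon (future C2), whose positive charge is stabilised as a para-quinone methide by the 4-hydroxy and 2-methoxy groups. The closest known reaction type is the chiral phosphoric acid catalysed inverse-electron-demand oxa-[4+2] cycloaddition of ortho-quinone methides, generated from ortho-hydroxybenzyl alcohols, with hydroxystyrenes to give 2-arylchromans. Ring C closes as a six-membered ring in an asynchronous [4+2] mode (in the stepwise limit a 6-exo-trig oxa-1,6-addition of the phenol to the para-quinone methide), forming C3–C4 and O1–C2. The single new stereocentre C2 is set by the catalyst, whose 3,3'-aryl groups screen one face of the bound styrene in the C–O bond-forming event, the remote side-chain stereocentres being spectators. The step needs head-to-tail regioselectivity, which the polarity of the two partners secures, and a fixed O1/8-alkyl pattern, which is secured because only the phenol between CH2OH and the side chain is free while O5 and O7 carry MOM groups; the isolated trisubstituted alkene is far less nucleophilic than the styrene and should not compete.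

**Step 14**
Reactants: 22 4-[(2S)-8-SC-5,7-bis(methoxymethoxy)-3,4-dihydro-2H-chromen-2-yl]-3-methoxyphenol
Product: 23 4-[(2S)-8-SC-5,7-bis(methoxymethoxy)-3,4-dihydro-2H-chromen-2-yl]-3-methoxyphenyl acetate
Conditions: Ac2O, pyridine, DMAP (cat.), CH2Cl2, 0 °C
Reagents that add atoms: acetic anhydride, CC(=O)OC(C)=O
Why: Acetylation of the only free hydroxyl makes ring B less electron-rich, which should suppress both acid-induced ionisation of the C2–O1 bond and hydride abstraction from C2 in the next step.

**Step 15**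
Reactants: 23 4-[(2S)-8-SC-5,7-bis(methoxymethoxy)-3,4-dihydro-2H-chromen-2-yl]-3-methoxyphenyl acetate
Product: 25 4-[(2S)-8-SC-5,7-bis(methoxymethoxy)-4-oxo-3,4-dihydro-2H-chromen-2-yl]-3-methoxyphenyl acetate, via flavan-4-ol 24 (not isolated)
Conditions: DDQ (2.3 equiv), CH2Cl2–aq. NaH2PO4/Na2HPO4 buffer pH 7 (10:1), 0 °C → rt
Reagents that add atoms: water, O
Why: In this quinone-mediated benzylic oxidation DDQ abstracts hydride from the ring-held C4–H, which is aligned with a ring A bearing three oxygen donors; water traps the cation and the resulting electron-rich benzylic alcohol is oxidised on to the ketone, whereas the side-chain benzylic CH2 cannot easily become coplanar with the ring and C2 is deactivated by the acetate.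

**Step 16**
Reactants: 25 4-[(2S)-8-SC-5,7-bis(methoxymethoxy)-4-oxo-3,4-dihydro-2H-chromen-2-yl]-3-methoxyphenyl acetate
Product: 26 (2S)-5,7-dihydroxy-2-(4-hydroxy-2-methoxyphenyl)-8-[(2R,3R)-4-hydroxy-3-methyl-2-(3-methylbut-2-en-1-yl)butyl]-2,3-dihydro-4H-chromen-4-one
Conditions: HCl (1.25 M in MeOH), THF, rt → 40 °C
Reagents that add atoms: none
Why: Acid-catalysed methanolysis removes both MOM acetals, the silyl ether and the aryl acetate in one operation under conditions mild enough that the flavanone C2 centre (no base present) and the trisubstituted alkene should be preserved.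

**Compound list**
1 | (S)-3-bromo-2-methylpropan-1-ol | BrC[C@@H](C)CO | starting material
2 | (S)-(3-bromo-2-methylpropoxy)(tert-butyl)dimethylsilane | BrC[C@@H](C)CO[Si](C)(C)C(C)(C)C | intermediate
3 | [(S)-3-(TBS-oxy)-2-methylpropyl]magnesium bromide | Br[Mg]C[C@@H](C)CO[Si](C)(C)C(C)(C)C | intermediate (not isolated)
4 | (R)-4-(TBS-oxy)-3-methylbutanoic acid | OC(=O)C[C@@H](C)CO[Si](C)(C)C(C)(C)C | intermediate
5 | (S)-4-benzyloxazolidin-2-one | O=C1N[C@@H](Cc2ccccc2)CO1 | starting material
6 | (R)-4-(TBS-oxy)-3-methylbutanoic pivalic anhydride | CC(C)(C)C(=O)OC(=O)C[C@@H](C)CO[Si](C)(C)C(C)(C)C | intermediate (not isolated)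
7 | (S)-4-benzyl-3-[(R)-4-(TBS-oxy)-3-methylbutanoyl]oxazolidin-2-one | O=C(C[C@@H](C)CO[Si](C)(C)C(C)(C)C)N1C(=O)OC[C@@H]1Cc1ccccc1 | intermediate
8 | sodium (Z)-enolate of 7 | [Na+].[O-]/C(=C\[C@@H](C)CO[Si](C)(C)C(C)(C)C)N1C(=O)OC[C@@H]1Cc1ccccc1 | intermediate (not isolated)
9 | (S)-4-benzyl-3-[(2S,3R)-4-(TBS-oxy)-3-methyl-2-(3-methylbut-2-en-1-yl)butanoyl]oxazolidin-2-one | O=C([C@@H](CC=C(C)C)[C@@H](C)CO[Si](C)(C)C(C)(C)C)N1C(=O)OC[C@@H]1Cc1ccccc1 | intermediate
10 | (2S,3R)-4-(TBS-oxy)-3-methyl-2-(3-methylbut-2-en-1-yl)butan-1-ol | OC[C@@H](CC=C(C)C)[C@@H](C)CO[Si](C)(C)C(C)(C)C | intermediate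
11 | tert-butyl{[(2R,3S)-3-(iodomethyl)-2,6-dimethylhept-5-en-1-yl]oxy}dimethylsilane | IC[C@@H](CC=C(C)C)[C@@H](C)CO[Si](C)(C)C(C)(C)C | intermediate
12 | 2,4,6-trihydroxybenzaldehyde | O=Cc1c(O)cc(O)cc1O | starting material
13 | 2-hydroxy-4,6-bis(methoxymethoxy)benzaldehyde | O=Cc1c(O)cc(OCOC)cc1OCOC | intermediate
14 | 2-hydroxy-3-iodo-4,6-bis(methoxymethoxy)benzaldehyde | O=Cc1c(O)c(I)c(OCOC)cc1OCOC | intermediate
15 | 2-formyl-6-iodo-3,5-bis(methoxymethoxy)phenyl acetate | CC(=O)Oc1c(I)c(OCOC)cc(OCOC)c1C=O | intermediate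
16 | [(2S,3R)-4-(TBS-oxy)-3-methyl-2-(3-methylbut-2-en-1-yl)butyl]zinc iodide | I[Zn]C[C@@H](CC=C(C)C)[C@@H](C)CO[Si](C)(C)C(C)(C)C | intermediate (not isolated)
17 | 2-SC-6-formyl-3,5-bis(methoxymethoxy)phenyl acetate | CC(=O)Oc1c(C[C@@H](CC=C(C)C)[C@@H](C)CO[Si](C)(C)C(C)(C)C)c(OCOC)cc(OCOC)c1C=O | intermediate
18 | 2-SC-6-(hydroxymethyl)-3,5-bis(methoxymethoxy)phenol | OCc1c(OCOC)cc(OCOC)c(C[C@@H](CC=C(C)C)[C@@H](C)CO[Si](C)(C)C(C)(C)C)c1O | intermediate
19 | 4-hydroxy-2-methoxybenzaldehyde | COc1cc(O)ccc1C=O | starting material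
20 | 4-ethenyl-3-methoxyphenol | COc1cc(O)ccc1C=C | intermediate
21 | 2-SC-3,5-bis(methoxymethoxy)-6-methylidenecyclohexa-2,4-dien-1-one (ortho-quinone methide) | C=C1C(OCOC)=CC(OCOC)=C(C[C@@H](CC=C(C)C)[C@@H](C)CO[Si](C)(C)C(C)(C)C)C1=O | intermediate (not isolated)
22 | 4-[(2S)-8-SC-5,7-bis(methoxymethoxy)-3,4-dihydro-2H-chromen-2-yl]-3-methoxyphenol | COc1cc(O)ccc1[C@@H]1CCc2c(OCOC)cc(OCOC)c(C[C@@H](CC=C(C)C)[C@@H](C)CO[Si](C)(C)C(C)(C)C)c2O1 | intermediate
23 | 4-[(2S)-8-SC-5,7-bis(methoxymethoxy)-3,4-dihydro-2H-chromen-2-yl]-3-methoxyphenyl acetate | COc1cc(OC(C)=O)ccc1[C@@H]1CCc2c(OCOC)cc(OCOC)c(C[C@@H](CC=C(C)C)[C@@H](C)CO[Si](C)(C)C(C)(C)C)c2O1 | intermediate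
24 | 4-[(2S)-8-SC-4-hydroxy-5,7-bis(methoxymethoxy)-3,4-dihydro-2H-chromen-2-yl]-3-methoxyphenyl acetate (C4 epimers) | COc1cc(OC(C)=O)ccc1[C@@H]1CC(O)c2c(OCOC)cc(OCOC)c(C[C@@H](CC=C(C)C)[C@@H](C)CO[Si](C)(C)C(C)(C)C)c2O1 | intermediate (not isolated)
25 | 4-[(2S)-8-SC-5,7-bis(methoxymethoxy)-4-oxo-3,4-dihydro-2H-chromen-2-yl]-3-methoxyphenyl acetate | COc1cc(OC(C)=O)ccc1[C@@H]1CC(=O)c2c(OCOC)cc(OCOC)c(C[C@@H](CC=C(C)C)[C@@H](C)CO[Si](C)(C)C(C)(C)C)c2O1 | intermediate
26 | (2S)-5,7-dihydroxy-2-(4-hydroxy-2-methoxyphenyl)-8-[(2R,3R)-4-hydroxy-3-methyl-2-(3-methylbut-2-en-1-yl)butyl]-2,3-dihydro-4H-chromen-4-one | COc1cc(O)ccc1[C@@H]1CC(=O)c2c(O)cc(O)c(C[C@@H](CC=C(C)C)[C@@H](C)CO)c2O1 | target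

**Totals**
Total step count: 16. Longest linear sequence: 12 steps (steps 1–6, 10, 11, 13–16).

**Steps most likely to fail**

Step 13. The methide may be consumed by self-condensation or by Friedel–Crafts attack of the electron-rich ring of 20, the vinylphenol may polymerise under acid, and enantioface discrimination may be poor because the methide carbon carries no substituent. The fallback sets out from 17 and comes back to the route at 26; it closes ring C with the C4 carbonyl already in place by the chalcone route. Excess MeMgBr (THF, 0 °C) adds to the aldehyde of 17 and removes the acetate to give the carbinol F1, which MnO2 (CH2Cl2) oxidises to the ortho-hydroxyacetophenone F2. Claisen–Schmidt condensation of F2 (KOH, EtOH–H2O) with 2-methoxy-4-(methoxymethoxy)benzaldehyde F3 (from 19, MOMCl, i-Pr2NEt) gives the 2'-hydroxychalcone F4. Oxa-Michael ring closure (NaOAc, EtOH, reflux) gives the protected flavanone as its C2 epimers F5 (2S) and F6 (2R), which are separated by preparative chromatography on a chiral phase. F5 is deprotected under the conditions of step 16 to give 26; C2 then rests on the separation and not on a catalyst, and step 15 is by-passed as well.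

Step 15. Hydride may be abstracted at the other benzylic CH2 (C1'') or at C2, or the C4 cation may lose a proton to a flav-3-ene that is oxidised further. The fallback sets out from 15 and comes back at 25; it changes the order of events so that the oxidation is run before the side chain is on the ring. 15 is reduced and deacetylated (NaBH4, MeOH, 0 °C, then K2CO3) to the iodo benzyl alcohol F7. F7 enters the cycloaddition with 20 under the conditions of step 13 to give the 8-iodoflavan F8. Acetylation as in step 14 gives F9, and DDQ oxidation as in step 15 gives the 8-iodoflavanone F10, a substrate with no second benzylic methylene and no alkene. Negishi coupling of F10 with the zinc reagent 16 under the conditions of step 10 then gives 25.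

Step 10. Oxidative addition and transmetalation at the di-ortho-substituted iodide may be slow, so that β-hydride elimination or protodezincation of 16, or its addition to the aldehyde, takes over. The fallback sets out from 11 and comes back at 17; it replaces the zinc reagent by a B-alkyl Suzuki–Miyaura coupling. Lithium–iodine exchange on 11 (t-BuLi, Et2O, −78 °C) and trapping with B-methoxy-9-borabicyclo[3.3.1]nonane gives the lithium alkyl(methoxy)borate F11, which is coupled with 15 without added base (PdCl2(dppf), THF–DMF, 50 °C) to give 17.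

**Further compounds**
F1 | step 13 | 1-[2-hydroxy-4,6-bis(methoxymethoxy)-3-SC-phenyl]ethan-1-ol (carbinol epimers) | CC(O)c1c(OCOC)cc(OCOC)c(C[C@@H](CC=C(C)C)[C@@H](C)CO[Si](C)(C)C(C)(C)C)c1O
F2 | step 13 | 1-[2-hydroxy-4,6-bis(methoxymethoxy)-3-SC-phenyl]ethan-1-one | CC(=O)c1c(OCOC)cc(OCOC)c(C[C@@H](CC=C(C)C)[C@@H](C)CO[Si](C)(C)C(C)(C)C)c1O
F3 | step 13 | 2-methoxy-4-(methoxymethoxy)benzaldehyde | COCOc1ccc(C=O)c(OC)c1
F4 | step 13 | (E)-1-[2-hydroxy-4,6-bis(methoxymethoxy)-3-SC-phenyl]-3-[2-methoxy-4-(methoxymethoxy)phenyl]prop-2-en-1-one | COCOc1ccc(/C=C/C(=O)c2c(OCOC)cc(OCOC)c(C[C@@H](CC=C(C)C)[C@@H](C)CO[Si](C)(C)C(C)(C)C)c2O)c(OC)c1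
F5 | step 13 | (2S)-2-[2-methoxy-4-(methoxymethoxy)phenyl]-5,7-bis(methoxymethoxy)-8-SC-2,3-dihydro-4H-chromen-4-one | COCOc1ccc([C@@H]2CC(=O)c3c(OCOC)cc(OCOC)c(C[C@@H](CC=C(C)C)[C@@H](C)CO[Si](C)(C)C(C)(C)C)c3O2)c(OC)c1
F6 | step 13 | (2R)-2-[2-methoxy-4-(methoxymethoxy)phenyl]-5,7-bis(methoxymethoxy)-8-SC-2,3-dihydro-4H-chromen-4-one | COCOc1ccc([C@H]2CC(=O)c3c(OCOC)cc(OCOC)c(C[C@@H](CC=C(C)C)[C@@H](C)CO[Si](C)(C)C(C)(C)C)c3O2)c(OC)c1
F7 | step 15 | 2-(hydroxymethyl)-6-iodo-3,5-bis(methoxymethoxy)phenol | OCc1c(OCOC)cc(OCOC)c(I)c1O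
F8 | step 15 | 4-[(2S)-8-iodo-5,7-bis(methoxymethoxy)-3,4-dihydro-2H-chromen-2-yl]-3-methoxyphenol | COc1cc(O)ccc1[C@@H]1CCc2c(OCOC)cc(OCOC)c(I)c2O1
F9 | step 15 | 4-[(2S)-8-iodo-5,7-bis(methoxymethoxy)-3,4-dihydro-2H-chromen-2-yl]-3-methoxyphenyl acetate | COc1cc(OC(C)=O)ccc1[C@@H]1CCc2c(OCOC)cc(OCOC)c(I)c2O1
F10 | step 15 | 4-[(2S)-8-iodo-5,7-bis(methoxymethoxy)-4-oxo-3,4-dihydro-2H-chromen-2-yl]-3-methoxyphenyl acetate | COc1cc(OC(C)=O)ccc1[C@@H]1CC(=O)c2c(OCOC)cc(OCOC)c(I)c2O1
F11 | step 10 | lithium 9-methoxy-9-[(2S,3R)-4-(TBS-oxy)-3-methyl-2-(3-methylbut-2-en-1-yl)butyl]-9-boranuidabicyclo[3.3.1]nonane | [Li+].CO[B-]1(C[C@@H](CC=C(C)C)[C@@H](C)CO[Si](C)(C)C(C)(C)C)C2CCCC1CCC2
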